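**Strategy.** Numbering: cyclopentane C1–C5, seven-membered ring C5–C10–C1. The bicycle is cut at C1–C10 and C5–C6. In the target, C6 and C9 of the seven-membered ring are 1,5-related through C5–C1–C10, and both bonds leave the cyclopentane on the face of the C4 oxygen. A cyclopentene (C1=C5) whose C4 alkoxide is tied through a diisopropylsilyl unit to the enol oxygen of cyclopentane-1,3-dione is therefore irradiated. Intramolecular [2+2] photocycloaddition, then fluoride-triggered retro-aldol cleavage of C6–C10, gives the cis-fused 6,9-dione: one operation closes the seven-membered ring and sets C1 and C5. Directed reduction at C6, C8 methylenation with reductive transposition at C9, and two acylations complete the route.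

Key step: step 5

Remark on the chemistry: all bicyclic compounds carry the target numbering; β is the cyclopentane face of the C4 oxygen, α the opposite face; the SMILES strings define the configurations. (S)-Enone 1 supplies C2 of the target in its final configuration.

Design remark: the C2 oxygen keeps the silyl group of 1 throughout. The tether in 12 is a dialkoxydiisopropylsilane, which buffered fluoride should open much faster than the neopentyl silyl ether at C2. Compound 12 is used without chromatography because its silyl enol linkage is hydrolytically labile.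

**Step 1**
Reactants: 1 (S)-4-(tert-butyldimethylsilyloxy)cyclopent-2-en-1-one; 2 methyllithium
Product: 4 tert-butyldimethyl{[(1S,2S)-2-methyl-4-(trimethylsilyloxy)cyclopent-3-en-1-yl]oxy}silane, via lithium dimethylcuprate 3 (not isolated)
Conditions: MeLi, CuI, Et2O, 0 °C; then 1, Me3SiCl, −78 °C; Et3N quench
Reagents that add atoms: lithium dimethylcuprate (3), [Li+].C[Cu-]C; chlorotrimethylsilane, C[Si](C)(C)Cl
Why: Conjugate addition of the organocuprate Me2CuLi places the methyl group on the β-carbon anti to the silyloxy group, and trapping of the regiodefined enolate as its silyl enol ether prevents β-elimination of the silyloxy group; the new methyl-bearing stereocentre is erased in step 2.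

**Step 2**
Reactants: 4 tert-butyldimethyl{[(1S,2S)-2-methyl-4-(trimethylsilyloxy)cyclopent-3-en-1-yl]oxy}silane
Product: 5 (S)-4-(tert-butyldimethylsilyloxy)-3-methylcyclopent-2-en-1-one
Conditions: Pd(OAc)2 (10 mol %), O2 (1 atm), DMSO, 25 °C
Reagents that add atoms: none
Why: Saegusa–Ito oxidation, in which the palladium enolate can undergo β-hydride elimination only toward the methyl-bearing carbon, so the double bond is regenerated next to the untouched silyloxy stereocentre.

**Step 3**
Reactants: 5 (S)-4-(tert-butyldimethylsilyloxy)-3-methylcyclopent-2-en-1-one; 6 isopropylmagnesium chloride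
Product: 7 (1S,4S)-4-(tert-butyldimethylsilyloxy)-1-isopropyl-3-methylcyclopent-2-en-1-ol (hydroxyl cis to the silyloxy group)
Conditions: iPrMgCl, CeCl3 (anhydrous), THF, −78 °C
Reagents that add atoms: isopropylmagnesium chloride (6), CC(C)[Mg]Cl
Why: 1,2-Addition of the weakly basic reagent formed from iPrMgCl and CeCl3 avoids enolisation and conjugate addition, and attack on the carbonyl face anti to the silyloxy group sets the carbinol centre (later C4) with its oxygen cis to the C2 oxygen.

**Step 4**
Reactants: 7 (1S,4S)-4-(tert-butyldimethylsilyloxy)-1-isopropyl-3-methylcyclopent-2-en-1-ol; 8 dichlorodiisopropylsilane; 9 cyclopentane-1,3-dione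
Product: 12 3-({[(1S,4S)-4-(tert-butyldimethylsilyloxy)-1-isopropyl-3-methylcyclopent-2-en-1-yl]oxy}diisopropylsilyloxy)cyclopent-2-en-1-one, via lithium alkoxide 10 (not isolated), via chlorosilyl ether 11 (not isolated)
Conditions: n-BuLi, THF, −78 °C; 8 (3 equiv), −78 °C → rt; excess 8 removed in vacuo; then 9, Et3N, CH2Cl2, 0 °C → rt; filtration, no chromatography
Reagents that add atoms: dichlorodiisopropylsilane (8), CC(C)[Si](Cl)(Cl)C(C)C; cyclopentane-1,3-dione (9), O=C1CCC(=O)C1
Why: Stepwise nucleophilic substitution at silicon (unsymmetrical silyl ketal formation): the hindered tertiary alkoxide displaces one chloride of the excess dichlorosilane, and the remaining Si–Cl bond is then taken by the oxygen of the dione enolate; no stereocentre is touched.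

**Step 5**
Reactants: 12 3-({[(1S,4S)-4-(tert-butyldimethylsilyloxy)-1-isopropyl-3-methylcyclopent-2-en-1-yl]oxy}diisopropylsilyloxy)cyclopent-2-en-1-one
Product: 15 2β-(tert-butyldimethylsilyloxy)-4β-hydroxy-4α-isopropyl-1α-methyl-cis-perhydroazulene-6,9-dione (H5 α), via cyclobutane photoadduct 13 (not isolated), via cyclobutanol 14 (not isolated)
Conditions: hν (medium-pressure Hg lamp, Pyrex filter), degassed MeCN (0.01 M), 0 °C; then Bu4NF/AcOH (1:1), THF, 0 °C → rt
Reagents that add atoms: none
Why: Excitation and intersystem crossing give the triplet of the vinylogous silyl ester, which bonds through its β-carbon C6 to C5 and then through C10 to the tertiary radical at C1; this is a de Mayo reaction run as an enone–alkene [2+2] photocycloaddition through a temporary silicon tether. The first bond closes a six-membered 1,3-dioxa-2-silacyclohexane and the 1,4-biradical then collapses to the cyclobutane; the seven-membered ring is not closed directly but appears when fluoride frees the C6 cyclobutanol and retro-aldol cleavage of C6–C10 enlarges the former dione ring by C1 and C5. C5 and C1 are both set by the O4–Si–O tether, which forces bonding on the face of the C4 oxygen, and the cis addition across C1=C5 leaves H5 and the C1 methyl cis. The step needs C6-to-C5 regiochemistry, β-face addition, and unmasking without loss of the C2 silyl ether or retro-aldol opening at C4–C5. The three-atom tether and the stability of the tertiary C1 radical secure the first two, and acetic-acid-buffered fluoride acting on the dialkoxysilane secures the third.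

**Step 6**
Reactants: 15 2β-(tert-butyldimethylsilyloxy)-4β-hydroxy-4α-isopropyl-1α-methyl-cis-perhydroazulene-6,9-dione
Product: 16 2β-(tert-butyldimethylsilyloxy)-4β,6α-dihydroxy-4α-isopropyl-1α-methyl-cis-perhydroazulen-9-one
Conditions: Me4NBH(OAc)3, MeCN/AcOH (1:1), −30 °C
Reagents that add atoms: none
Why: Hydroxyl-directed Evans–Saksena reduction, in which the borohydride bound to the C4 oxygen delivers hydride to the face of the C6 carbonyl turned toward O4 and so sets the 6α-alcohol, while the C9 ketone, which has no β-hydroxyl, is left alone.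

**Step 7**
Reactants: 16 2β-(tert-butyldimethylsilyloxy)-4β,6α-dihydroxy-4α-isopropyl-1α-methyl-cis-perhydroazulen-9-one
Product: 17 4β,6α-O-isopropylidene acetal of 16 (C9 ketone and C2 silyl ether retained)
Conditions: 2-methoxypropene, pyridinium p-toluenesulfonate (cat.), CH2Cl2, 0 °C
Reagents that add atoms: 2-methoxypropene, COC(C)=C
Why: Acid-catalysed acetonide formation ties the tertiary C4 and secondary C6 hydroxyls into a six-membered acetal, which removes both acidic protons and any hemiketal formation with the C9 ketone before the enolate chemistry.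

**Step 8**
Reactants: 17 4β,6α-O-isopropylidene acetal of 16; 18 N,N-dimethylmethyleneiminium iodide
Product: 22 8-methylene-9-ketone (acetonide and C2 silyl ether retained), via C8 lithium enolate 19 (not isolated), via Mannich base 20 (not isolated), via trimethylammonium iodide 21 (not isolated)
Conditions: LiN(iPr)2, THF, −78 °C; 18, −78 °C → rt; then MeI, CH2Cl2, rt; then NaHCO3 (aq), CH2Cl2, rt; used at once
Reagents that add atoms: N,N-dimethylmethyleneiminium iodide (18), C[N+](C)=C.[I-]
Why: Kinetic deprotonation occurs at C8 and not at the neopentyl C10 beside the quaternary C1, and Mannich aminomethylation of that enolate followed by N-methylation and Hofmann-type elimination gives the exocyclic enone; the transient C8 stereocentre is lost.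

**Step 9**
Reactants: 22 8-methylene-9-ketone
Product: 24 8-methyl-8-en-9-yl trifluoromethanesulfonate (acetonide and C2 silyl ether retained), via tetrasubstituted lithium enolate 23 (not isolated)
Conditions: LiBH(s-Bu)3, THF, −78 °C; then PhNTf2, −78 → 0 °C
Reagents that add atoms: N-phenylbis(trifluoromethanesulfonimide), O=S(=O)(N(c1ccccc1)S(=O)(=O)C(F)(F)F)C(F)(F)F
Why: Conjugate reduction of the s-cis exocyclic enone by the bulky borohydride turns the methylene into the C8 methyl and gives the C8=C9 enolate regiospecifically, and O-triflation fixes that regiochemistry.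

**Step 10**
Reactants: 24 8-methyl-8-en-9-yl trifluoromethanesulfonate
Product: 25 2β-(tert-butyldimethylsilyloxy)-4β,6α-isopropylidenedioxy-4α-isopropyl-1α,8-dimethyl-cis-octahydroazul-8-ene
Conditions: Pd(OAc)2 (5 mol %), PPh3 (10 mol %), HCO2H, Bu3N, DMF, 60 °C
Reagents that add atoms: none
Why: Palladium-catalysed formate reduction of an enol triflate (oxidative addition of zerovalent palladium into the C9–O bond, formate exchange, decarboxylation, reductive elimination) replaces the triflate by hydrogen without moving the C8=C9 double bond.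

**Step 11**
Reactants: 25 2β-(tert-butyldimethylsilyloxy)-4β,6α-isopropylidenedioxy-4α-isopropyl-1α,8-dimethyl-cis-octahydroazul-8-ene
Product: 26 2β-hydroxy-4β,6α-isopropylidenedioxy-4α-isopropyl-1α,8-dimethyl-cis-octahydroazul-8-ene
Conditions: Bu4NF, THF, rt → 50 °C
Reagents that add atoms: none
Why: Fluoride-mediated desilylation, which can be forced on the hindered neopentyl silyl ether because the acetonide and the alkene are inert to fluoride.

**Step 12**
Reactants: 26 2β-hydroxy-4β,6α-isopropylidenedioxy-4α-isopropyl-1α,8-dimethyl-cis-octahydroazul-8-ene; 27 angelic acid ((Z)-2-methylbut-2-enoic acid)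
Product: 29 2β-angeloyloxy-4β,6α-isopropylidenedioxy-4α-isopropyl-1α,8-dimethyl-cis-octahydroazul-8-ene, via mixed anhydride 28 (not isolated)
Conditions: 2,4,6-trichlorobenzoyl chloride, Et3N, toluene, rt; then 26, 75 °C
Reagents that add atoms: angelic acid (27), C/C=C(/C)C(=O)O
Why: Yamaguchi esterification without a nucleophilic catalyst, in which the only free hydroxyl attacks the less hindered angeloyl carbonyl of the mixed anhydride; the absence of DMAP suppresses Z-to-E isomerisation, and C2 keeps its configuration because its C–O bond is not broken.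

**Step 13**
Reactants: 29 2β-angeloyloxy-4β,6α-isopropylidenedioxy-4α-isopropyl-1α,8-dimethyl-cis-octahydroazul-8-ene
Product: 30 2β-angeloyloxy-4α-isopropyl-1α,8-dimethyl-cis-octahydroazul-8-ene-4β,6α-diol
Conditions: pyridinium p-toluenesulfonate, MeOH, rt
Reagents that add atoms: none
Why: Mild acid-catalysed transketalisation to methanol removes the strained acetonide, and the angelate, the trisubstituted alkene and the tertiary alcohol tolerate the weak acid.

**Step 14**
Reactants: 30 2β-angeloyloxy-4α-isopropyl-1α,8-dimethyl-cis-octahydroazul-8-ene-4β,6α-diol; 31 3,4,5-trimethoxybenzoyl chloride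
Product: 32 CNP0112256.1 (2β-angeloyloxy-4β-hydroxy-6α-(3,4,5-trimethoxybenzoyloxy) ester)
Conditions: pyridine, DMAP (cat.), CH2Cl2, 0 °C → rt
Reagents that add atoms: 3,4,5-trimethoxybenzoyl chloride (31), COc1cc(C(=O)Cl)cc(OC)c1OC
Why: DMAP-catalysed O-acylation takes the secondary C6 hydroxyl with retention, while the tertiary, isopropyl-flanked C4 hydroxyl does not react.

**Compound list**
1 | (S)-4-(tert-butyldimethylsilyloxy)cyclopent-2-en-1-one | CC(C)(C)[Si](C)(C)O[C@H]1CC(=O)C=C1 | starting material
2 | methyllithium | C[Li] | starting material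
3 | lithium dimethylcuprate | [Li+].C[Cu-]C | intermediate
4 | tert-butyldimethyl{[(1S,2S)-2-methyl-4-(trimethylsilyloxy)cyclopent-3-en-1-yl]oxy}silane | C[C@H]1C=C(O[Si](C)(C)C)C[C@@H]1O[Si](C)(C)C(C)(C)C | intermediate
5 | (S)-4-(tert-butyldimethylsilyloxy)-3-methylcyclopent-2-en-1-one | CC1=CC(=O)C[C@@H]1O[Si](C)(C)C(C)(C)C | intermediate
6 | isopropylmagnesium chloride | CC(C)[Mg]Cl | starting material
7 | (1S,4S)-4-(tert-butyldimethylsilyloxy)-1-isopropyl-3-methylcyclopent-2-en-1-ol | CC(C)(C)[Si](C)(C)O[C@H]1C[C@](O)(C(C)C)C=C1C | intermediate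
8 | dichlorodiisopropylsilane | CC(C)[Si](Cl)(Cl)C(C)C | starting material
9 | cyclopentane-1,3-dione | O=C1CCC(=O)C1 | starting material
10 | lithium alkoxide of 7 | CC(C)(C)[Si](C)(C)O[C@H]1C[C@](O[Li])(C(C)C)C=C1C | intermediate
11 | chlorodiisopropylsilyl ether of 7 | CC(C)(C)[Si](C)(C)O[C@H]1C[C@](O[Si](Cl)(C(C)C)C(C)C)(C(C)C)C=C1C | intermediate
12 | silicon-tethered photoprecursor (silyl ketal of 7 and the enol of 9) | CC(C)(C)[Si](C)(C)O[C@H]1C[C@](O[Si](C(C)C)(C(C)C)OC2=CC(=O)CC2)(C(C)C)C=C1C | intermediate
13 | cis-anti-cis cyclobutane photoadduct with intact O4–Si–O6 bridge | CC(C)(C)[Si](C)(C)O[C@H]1C[C@@]2(C(C)C)O[Si](C(C)C)(C(C)C)O[C@@]34CCC(=O)[C@H]3[C@]1(C)[C@@H]24 | intermediate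
14 | desilylated cyclobutanol (C6–OH, C9 ketone) | CC(C)(C)[Si](C)(C)O[C@H]1C[C@](O)(C(C)C)[C@@H]2[C@@]1(C)[C@H]3C(=O)CC[C@@]23O | intermediate
15 | 2β-(tert-butyldimethylsilyloxy)-4β-hydroxy-4α-isopropyl-1α-methyl-cis-perhydroazulene-6,9-dione | CC(C)(C)[Si](C)(C)O[C@H]1C[C@](O)(C(C)C)[C@H]2C(=O)CCC(=O)C[C@@]12C | intermediate
16 | 2β-(tert-butyldimethylsilyloxy)-4β,6α-dihydroxy-4α-isopropyl-1α-methyl-cis-perhydroazulen-9-one | CC(C)(C)[Si](C)(C)O[C@H]1C[C@](O)(C(C)C)[C@H]2[C@H](O)CCC(=O)C[C@@]12C | intermediate
17 | 4β,6α-O-isopropylidene acetal of 16 | CC(C)(C)[Si](C)(C)O[C@H]1C[C@@]2(C(C)C)OC(C)(C)O[C@@H]3CCC(=O)C[C@]1(C)[C@@H]23 | intermediate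
18 | N,N-dimethylmethyleneiminium iodide | C[N+](C)=C.[I-] | starting material
19 | C8=C9 lithium enolate of 17 | CC(C)(C)[Si](C)(C)O[C@H]1C[C@@]2(C(C)C)OC(C)(C)O[C@@H]3CC=C(O[Li])C[C@]1(C)[C@@H]23 | intermediate
20 | 8-(dimethylaminomethyl)-9-ketone (C8 epimers) | CC(C)(C)[Si](C)(C)O[C@H]1C[C@@]2(C(C)C)OC(C)(C)O[C@@H]3CC(CN(C)C)C(=O)C[C@]1(C)[C@@H]23 | intermediate
21 | 8-(trimethylammoniomethyl)-9-ketone iodide | CC(C)(C)[Si](C)(C)O[C@H]1C[C@@]2(C(C)C)OC(C)(C)O[C@@H]3CC(C[N+](C)(C)C)C(=O)C[C@]1(C)[C@@H]23.[I-] | intermediate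
22 | 8-methylene-9-ketone | CC(C)(C)[Si](C)(C)O[C@H]1C[C@@]2(C(C)C)OC(C)(C)O[C@@H]3CC(=C)C(=O)C[C@]1(C)[C@@H]23 | intermediate
23 | lithium 8-methyl-8-en-9-olate | CC(C)(C)[Si](C)(C)O[C@H]1C[C@@]2(C(C)C)OC(C)(C)O[C@@H]3CC(C)=C(O[Li])C[C@]1(C)[C@@H]23 | intermediate
24 | 8-methyl-8-en-9-yl trifluoromethanesulfonate | CC(C)(C)[Si](C)(C)O[C@H]1C[C@@]2(C(C)C)OC(C)(C)O[C@@H]3CC(C)=C(OS(=O)(=O)C(F)(F)F)C[C@]1(C)[C@@H]23 | intermediate
25 | 2β-silyloxy 4β,6α-acetonide 8-ene | CC(C)(C)[Si](C)(C)O[C@H]1C[C@@]2(C(C)C)OC(C)(C)O[C@@H]3CC(C)=CC[C@]1(C)[C@@H]23 | intermediate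
26 | 2β-hydroxy 4β,6α-acetonide 8-ene | O[C@H]1C[C@@]2(C(C)C)OC(C)(C)O[C@@H]3CC(C)=CC[C@]1(C)[C@@H]23 | intermediate
27 | angelic acid | C/C=C(/C)C(=O)O | starting material
28 | angelic 2,4,6-trichlorobenzoic anhydride | C/C=C(/C)C(=O)OC(=O)c1c(Cl)cc(Cl)cc1Cl | intermediate
29 | 2β-angeloyloxy 4β,6α-acetonide 8-ene | C/C=C(/C)C(=O)O[C@H]1C[C@@]2(C(C)C)OC(C)(C)O[C@@H]3CC(C)=CC[C@]1(C)[C@@H]23 | intermediate
30 | 2β-angeloyloxy 4β,6α-diol | C/C=C(/C)C(=O)O[C@H]1C[C@](O)(C(C)C)[C@H]2[C@H](O)CC(C)=CC[C@@]12C | intermediate
31 | 3,4,5-trimethoxybenzoyl chloride | COc1cc(C(=O)Cl)cc(OC)c1OC | starting material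
32 | CNP0112256.1 | C/C=C(/C)C(=O)O[C@H]1C[C@](O)(C(C)C)[C@H]2[C@H](OC(=O)c3cc(OC)c(OC)c(OC)c3)CC(C)=CC[C@@]12C | target

**Step count.** Total: 14 steps. Longest linear sequence: 14 steps, from 1 to 32.

**Steps most likely to fail**

1. Step 5. The silyl enol linkage of 12 may hydrolyse before or during irradiation. The 1,4-biradical may revert instead of closing beside the C2 silyl ether. Unmasking may also cost the C2 silyl group or trigger base-induced retro-aldol opening at C4–C5 or epimerisation at C5. The fallback sets out from alcohol 7 and replaces the silicon tether by a chromatographable formaldehyde acetal that is unravelled by acid instead of fluoride. KN(SiMe3)2 and MeSCH2Cl/NaI in THF should give the methylthiomethyl ether F1. SO2Cl2 in CH2Cl2 at −78 °C, with cyclohexene to scavenge the sulfenyl chloride, converts it into the chloromethyl ether F2. This O-alkylates dione 9 (iPr2NEt) to the acetal-tethered vinylogous ester F3. Irradiation as in step 5 should form the same C5–C6 and C1–C10 bonds and give the dioxane-bridged cyclobutane photoadduct F4. TsOH·H2O in wet THF then opens this donor–acceptor cyclobutane with loss of formaldehyde, and the route is rejoined at dione 15.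

2. Step 8. Enolisation may not discriminate fully between C8 and C10, and the exocyclic enone may dimerise or isomerise into the ring during the elimination. The fallback sets out from ketone 17. LiN(iPr)2 and MeI at −78 °C should give the 8-methyl ketone F5. Equilibration with BrMgN(iPr)2 in Et2O at rt should favour the more substituted bromomagnesium enolate F6, which is trapped with PhNTf2. The route is rejoined at triflate 24, so steps 8 and 9 are both bypassed.

3. Step 12. Acylation of the neopentyl C2 hydroxyl may be slow, and prolonged heating may isomerise the angeloyl unit to the E (tigloyl) isomer. The fallback sets out from alcohol 26 and builds the Z double bond on the ester. Esterification with 2-[bis(2,2,2-trifluoroethoxy)phosphoryl]propanoic acid (dicyclohexylcarbodiimide, DMAP, CH2Cl2) should give the phosphonopropanoate ester F7. Still–Gennari olefination with acetaldehyde (KN(SiMe3)2, 18-crown-6, THF, −78 °C) should then form the Z-2-methylbut-2-enoate, and the route is rejoined at angelate 29.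

**Further compounds**
F1 | step 5 | methylthiomethyl ether of 7 | CC(C)(C)[Si](C)(C)O[C@H]1C[C@](OCSC)(C(C)C)C=C1C
F2 | step 5 | chloromethyl ether of 7 | CC(C)(C)[Si](C)(C)O[C@H]1C[C@](OCCl)(C(C)C)C=C1C
F3 | step 5 | formaldehyde-acetal-tethered vinylogous ester | CC(C)(C)[Si](C)(C)O[C@H]1C[C@](OCOC2=CC(=O)CC2)(C(C)C)C=C1C
F4 | step 5 | dioxane-bridged cyclobutane photoadduct | CC(C)(C)[Si](C)(C)O[C@H]1C[C@@]2(C(C)C)OCO[C@@]34CCC(=O)[C@H]3[C@]1(C)[C@@H]24
F5 | step 8 | 8-methyl-9-ketone (C8 epimers) | CC(C)(C)[Si](C)(C)O[C@H]1C[C@@]2(C(C)C)OC(C)(C)O[C@@H]3CC(C)C(=O)C[C@]1(C)[C@@H]23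
F6 | step 8 | bromomagnesium 8-methyl-8-en-9-olate | CC(C)(C)[Si](C)(C)O[C@H]1C[C@@]2(C(C)C)OC(C)(C)O[C@@H]3CC(C)=C(O[Mg]Br)C[C@]1(C)[C@@H]23
F7 | step 12 | 2-[bis(2,2,2-trifluoroethoxy)phosphoryl]propanoate of 26 | CC(C(=O)O[C@H]1C[C@@]2(C(C)C)OC(C)(C)O[C@@H]3CC(C)=CC[C@]1(C)[C@@H]23)P(=O)(OCC(F)(F)F)OCC(F)(F)F
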